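Early minutes are where these flasks can be read, so start there when you take over the bench.

| setting | spring | dawn | autumn | noon | winter |
|---|---|---|---|---|---|
| starting material | 0.600 M | 0.240 M | 0.600 M | 1.20 M | 2.80 M |
| reagent | 1.50 M | 1.14 M | 1.50 M | 1.50 M | 1.50 M |
| free catalyst | 0.0300 M | 0.0300 M | 0.0150 M | 0.0300 M | 0.0300 M |
| time |  |  |  |  | 73 min |

- spring run (time / min: [product] / M): 2.9: 0.0221; 5.0: 0.0362; 8.5: 0.0569; 15: 0.0943; 25: 0.1315; 43: 0.1819; 73: 0.2325
- dawn run (time / min: [product] / M): 2.9: 0.0154; 5.0: 0.0181; 8.5: 0.0285; 15: 0.0481; 25: 0.0671; 43: 0.0858; 73: 0.1099
- autumn run (time / min: [product] / M): 2.9: 0.0147; 5.0: 0.0197; 8.5: 0.0339; 15: 0.0517; 25: 0.0828; 43: 0.1166; 73: 0.1627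
- noon run (time / min: [product] / M): 2.9: 0.0326; 5.0: 0.0553; 8.5: 0.0924; 15: 0.1394; 25: 0.2093; 43: 0.2921; 73: 0.3842

(each reading ± 0.002 M)

- Overall: starting material + reagent -> product, with free catalyst as catalyst.
- Constant volume, constant temperature.
- Readings of a species count what is bound in complexes too.
- "The second partner" is reagent.
- An order is taken over about fifteen percent of the charge, up and down.

* apparent order in [reagent] of the starting rate, round the charge of the spring run (the rate where two percent of its starting material have turned into product)
* apparent order in [starting material] of the starting rate, round the charge of the spring run (the rate where two percent of its starting material have turned into product) (one fixed amount of product, the same in the runs compared)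
* product in the winter run at 73 min, as a share of the starting material charged

Over the first 5.0 min, the spring flask made product at 0.00724 M min⁻¹. The noon flask, with twice the starting material, made it at 0.0111 M min⁻¹. From these two readings, each with its scatter, I take an order in c(starting material) of 0.611.

The noon rate does not last. At 73 min the noon flask holds 0.3842 M, which its early rate would have made in 34.7 min. Call that the working minutes, the product at 73 min divided by the early rate of the same flask.

The winter flask has the reagent and free catalyst charges of the noon flask, so I carry the noon working minutes over to it. Leave the free catalyst charge alone, since the working minutes were read at that charge. The reagent order stays open, because the dawn flask moves both charges, but the winter reckoning does not need it.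

Scaling the noon rate by the order gives about 0.0186 M min⁻¹ for the winter flask. Over the working minutes, that puts 0.645 M of product in it at 73 min, or 23.0% of its charge. By the overall equation, about 2.16 M of starting material and 0.855 M of reagent remain. The winter charge lies beyond the span of the order, so this is my reckoning, not a reading.

The forecast gives 0.2 for the reagent order, 0.7 for the starting material order and 20% for the winter share, holding that “the loss follows time”, whereas my reckoning gave 0.611 for the starting material order and 23.0% for the winter share.

The flask gives 0.068 for the reagent order, 0.71 for the starting material order and 23.6% for the winter share.

    free catalyst + starting material → loaded catalyst + by-product (0.9420 L mol⁻¹ min⁻¹)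
    loaded catalyst + reagent → product + free catalyst (2.988 L mol⁻¹ min⁻¹)
    2 free catalyst → 2 spent catalyst (0.9120 L mol⁻¹ min⁻¹)
    2 starting material ⇌ idle substrate dimer, settled at all times (1.230 L mol⁻¹)

The winter share is 0.662 M of product, which over the noon working minutes of 34.7 min corresponds to an early rate of 0.0191 M min⁻¹. It stands at 23.6% because two free catalyst turn into spent catalyst while two starting material pair to idle substrate dimer; without the first the winter flask reaches 42.1%, without the second 47.8%. The readings give 32.1 min of working minutes in the spring flask and 41.3 min in the autumn flask, which holds half the free catalyst of the spring flask, and the first half-life of free catalyst by that turning step alone is 18.3 min at the spring charge against 36.5 min at the autumn charge.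

The readings are simulated with constants of no real substance, and the scatter is random.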